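The route reads ring B (C5–C6–C7–C8–C9–C10) of the trans-decalin as a Diels–Alder adduct and the C8 exocyclic methylene as a masked C8=C9 alkene that carries a CH2SiMe3 group. An intramolecular Diels–Alder reaction of an acyclic triene joins C5 to C10 and C6 to C7 in one operation, closes ring A (C1–C5, C10) and ring B, and sets the quaternary C10 and C5. The precursor carries a 2-(silylmethyl)-1,3-diene with a stereodefined tetrasubstituted C9=C10 bond, a four-carbon tether bearing the C3 acetate and the quaternary C4, and an (E)-vinyl sulfone as activated, later traceless dienophile. Protodesilylation finally sets C9 and unveils the methylene.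

Key step: step 14

Remark: labdane numbering is used for all atoms (C1–C10 decalin, C11–C16 side chain, C17 on C8, C18 and C19 the methyl and ester carbon on C4, C20 the methyl on C10). TBS = tert-butyldimethylsilyl. Compounds 1, 5, 9, 15, 19 and 23 are taken as commercial.

Step 1
Reactants: 1 3-methylbut-2-en-1-ol (prenol)
Product: 2 tert-butyldimethyl[(3-methylbut-2-en-1-yl)oxy]silane
Conditions: TBSCl, imidazole, CH2Cl2, 0 °C to rt
Reagents that add atoms: tert-butyldimethylsilyl chloride, CC(C)(C)[Si](C)(C)Cl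
Why: Imidazole-promoted silylation of a primary allylic alcohol gives an ether that tolerates the later strong bases and hydride.

Step 2
Reactants: 2 prenyl TBS ether
Product: 3 (2E)-4-(tert-butyldimethylsilyloxy)-2-methylbut-2-en-1-ol
Conditions: SeO2 (0.5 equiv), t-BuOOH, salicylic acid (cat.), CH2Cl2, rt
Reagents that add atoms: selenium dioxide (catalytic oxygen carrier), O=[Se]=O; tert-butyl hydroperoxide (terminal oxidant), CC(C)(C)OO
Why: SeO2 allylic oxidation (ene reaction then [2,3]-shift) attacks the (E)-methyl group of the trisubstituted alkene, which fixes the (E)-geometry of the later C13=C14 bond.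

Step 3
Reactants: 3 allylic alcohol
Product: 4 [(2E)-4-bromo-3-methylbut-2-en-1-yl]oxy(tert-butyl)dimethylsilane
Conditions: CBr4, PPh3, CH2Cl2, 0 °C
Reagents that add atoms: carbon tetrabromide, BrC(Br)(Br)Br
Why: Appel bromination replaces the primary allylic hydroxyl by SN2 under neutral conditions without allylic transposition.

Step 4
Reactants: 5 methyl 2-methyl-3-oxobutanoate; 4 allylic bromide
Product: 7 methyl (6E)-8-(tert-butyldimethylsilyloxy)-2,6-dimethyl-3-oxooct-6-enoate (racemic at C2), via acetoacetate dianion 6 (not isolated)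
Conditions: NaH, THF, 0 °C; n-BuLi, 0 °C; then 4, 0 °C; aq. NH4Cl
Reagents that add atoms: none
Why: In the acetoacetate dianion γ-alkylation the terminal carbanion is the more nucleophilic site and displaces the allylic bromide, which forms the C11–C12 bond and leaves a ketone at C9.

Step 5
Reactants: 7 β-keto ester
Product: 8 methyl (2E,6E)-8-(tert-butyldimethylsilyloxy)-2,6-dimethyl-3-(tosyloxy)octa-2,6-dienoate
Conditions: TsCl, TMEDA, MeCN, 0 °C to rt
Reagents that add atoms: p-toluenesulfonyl chloride, Cc1ccc(cc1)S(=O)(=O)Cl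
Why: Lithium-free, amine-mediated O-sulfonylation of an α-substituted β-keto ester runs through the non-chelated enolate and should give the (E)-enol tosylate (OTs trans to CO2Me), which stores the geometry of the later C9=C10 bond.

Step 6
Reactants: 8 enol tosylate; 9 (2-bromoprop-2-en-1-yl)trimethylsilane
Product: 12 methyl (2E,6E)-8-(tert-butyldimethylsilyloxy)-2,6-dimethyl-3-[3-(trimethylsilyl)prop-1-en-2-yl]octa-2,6-dienoate, via alkenyllithium 10 (not isolated), via alkenylzinc chloride 11 (not isolated)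
Conditions: 9, t-BuLi (2 equiv), Et2O, −78 °C; ZnCl2, THF; then 8, Pd(OAc)2/SPhos (cat.), THF, 50 °C
Reagents that add atoms: none
Why: Negishi coupling of an enol tosylate proceeds with retention at the C–O carbon, so the C7=C8(CH2SiMe3) unit is placed cis to the C20 methyl and the tetrasubstituted diene is obtained with defined geometry.

Step 7
Reactants: 12 dienoate
Product: 13 (2E,6E)-8-(tert-butyldimethylsilyloxy)-2,6-dimethyl-3-[3-(trimethylsilyl)prop-1-en-2-yl]octa-2,6-dien-1-ol
Conditions: DIBAL-H, CH2Cl2, −78 °C; Rochelle salt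
Reagents that add atoms: none
Why: DIBAL-H reduces the conjugated ester by 1,2-addition to the allylic alcohol (C1) and leaves the allylsilane and silyl ether untouched.

Step 8
Reactants: 13 allylic alcohol
Product: 14 (2E,6E)-1-bromo-8-(tert-butyldimethylsilyloxy)-2,6-dimethyl-3-[3-(trimethylsilyl)prop-1-en-2-yl]octa-2,6-diene
Conditions: CBr4, PPh3, 2,6-lutidine, CH2Cl2, −30 °C
Reagents that add atoms: carbon tetrabromide, BrC(Br)(Br)Br
Why: Buffered Appel bromination is an SN2 process at the primary carbon, so the olefin geometry is kept and the acid-labile allylsilane is spared.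

Step 9
Reactants: 14 allylic bromide; 15 N-tert-butylethanimine
Product: 18 (4E,8E)-10-(tert-butyldimethylsilyloxy)-4,8-dimethyl-5-[3-(trimethylsilyl)prop-1-en-2-yl]deca-4,8-dienal, via lithiated imine 16 (not isolated), via alkylated imine 17 (not isolated)
Conditions: 15, LDA, THF, −78 °C; then 14, −78 to 0 °C; aq. tartaric acid buffer (pH 5), rt
Reagents that add atoms: water, O
Why: Metalloenamine (aza-enolate) alkylation uses the imine as an acetaldehyde enolate equivalent to add C2 and C3 by SN2, and the weakly acidic hydrolysis frees the aldehyde without protodesilylation.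

Step 10
Reactants: 18 aldehyde; 19 (4S)-4-benzyl-3-propanoyl-1,3-oxazolidin-2-one
Product: 21 (4S)-4-benzyl-3-[(2S,3R,6E,10E)-12-(tert-butyldimethylsilyloxy)-3-hydroxy-2,6,10-trimethyl-7-[3-(trimethylsilyl)prop-1-en-2-yl]dodeca-6,10-dienoyl]-1,3-oxazolidin-2-one, via boron enolate 20 (not isolated)
Conditions: 19, Bu2BOTf, i-Pr2NEt, CH2Cl2, −78 to 0 °C; then 18, −78 °C; pH 7 buffer, MeOH, H2O2, 0 °C
Reagents that add atoms: none
Why: The Evans syn-aldol reaction of the (Z)-boron enolate through a Zimmerman–Traxler transition state lets the (S)-benzyl auxiliary set the carbinol C3 as (R), the 3α-oxygen of the target, while the configuration at C4 is provisional.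

Step 11
Reactants: 21 aldol adduct
Product: 22 methyl (2S,3R,6E,10E)-12-(tert-butyldimethylsilyloxy)-3-hydroxy-2,6,10-trimethyl-7-[3-(trimethylsilyl)prop-1-en-2-yl]dodeca-6,10-dienoate
Conditions: NaOMe, MeOH, 0 °C
Reagents that add atoms: sodium methoxide, [Na+].[O-]C
Why: Methanolysis at the exocyclic imide carbonyl removes the auxiliary and installs the C19 methyl ester needed for the dianion chemistry and for the target.

Step 12
Reactants: 22 β-hydroxy ester; 23 (E)-1,2-bis(phenylsulfonyl)ethene
Product: 25 methyl (2R,3R,6E,10E)-12-(tert-butyldimethylsilyloxy)-3-hydroxy-2,6,10-trimethyl-2-[(E)-2-(phenylsulfonyl)ethenyl]-7-[3-(trimethylsilyl)prop-1-en-2-yl]dodeca-6,10-dienoate, via dilithium dianion 24 (not isolated)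
Conditions: LDA (2.3 equiv), THF, −78 to −30 °C; then 23, −78 °C; aq. NH4Cl
Reagents that add atoms: none
Why: In this Frater–Seebach alkylation the chelated alkoxide–enolate is attacked on the face anti to the C2 chain by the bis-sulfone, and E1cB loss of sulfinate (addition–elimination vinylation of an ester enolate) then gives the quaternary C4 with methyl syn and vinyl anti to the C3 oxygen together with the (E)-vinyl sulfone.

Step 13
Reactants: 25 hydroxy vinyl sulfone
Product: 26 3-O-acetate of 25 (Diels–Alder triene)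
Conditions: Ac2O, Et3N, DMAP (cat.), CH2Cl2, rt
Reagents that add atoms: acetic anhydride, CC(=O)OC(C)=O
Why: DMAP-catalysed acylation acetylates the hindered secondary alcohol, and the quaternary C4 rules out isomerisation of the vinyl sulfone under the basic conditions.

Step 14
Reactants: 26 triene acetate
Product: 27 methyl 3α-acetoxy-15-(tert-butyldimethylsilyloxy)-6α-(phenylsulfonyl)-17-(trimethylsilyl)labda-8(9),13E-dien-19-oate (5α-H, 10β-CH3)
Conditions: PhMe (0.01 M), BHT (cat.), sealed tube, 150 °C
Reagents that add atoms: none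
Why: Thermal, concerted but asynchronous [4+2] cycloaddition of the electron-rich C7=C8–C9=C10 diene (tetra-alkylated, HOMO raised by the allylic C–Si bond) with the sulfonyl-activated C5=C6 dienophile; the closest known type is the type-1 intramolecular Diels–Alder reaction of (E)-1-sulfonyl-1,7,9-decatrienes. Ring A (C10–C1–C2–C3–C4–C5) is closed by the C5–C10 bond through the four-atom tether in a chair-like array (fused mode), and ring B (C5–C6–C7–C8–C9–C10) is the new cyclohexene closed by both bonds. C5 and C10 should come out trans because the tether is the outside and the methyl the inside substituent of the diene terminus and the tether reacts in the exo (anti) orientation with the sulfonyl group endo, which keeps the bulky quaternary C4 away from the diene and its C9 chain. The π-face is fixed by C4 and C3: the chair with pseudoaxial C4–CO2Me and C3–OAc and pseudoequatorial C4–CH3 avoids a syn-pentane contact between the C4 methyl and the inside C10 methyl and keeps the C–OAc and C–CO2Me dipoles anti, which leads to 10β-CH3 and 5α-H. C6 (sulfonyl α) follows from the (E)-alkene and is erased in step 15. The step needs exo-tether over endo-tether selectivity, one π-face and a rate above the [1,5]-hydrogen shift open to the (Z)-methyl diene; sulfone activation, the Thorpe–Ingold effect of C4 and the moderate temperature should secure these.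

Step 15
Reactants: 27 cycloadduct
Product: 28 methyl 3α-acetoxy-15-(tert-butyldimethylsilyloxy)-17-(trimethylsilyl)labda-8(9),13E-dien-19-oate
Conditions: Na(Hg) (6%), Na2HPO4, MeOH/THF, −20 to 0 °C
Reagents that add atoms: none
Why: Buffered sodium amalgam desulfonylation cleaves the secondary C6–S bond by electron transfer to leave the C6 methylene, and the neopentyl C3 acetate should resist the buffered methanol.

Step 16
Reactants: 28 allylsilane
Product: 29 methyl 3α-acetoxy-15-hydroxylabda-8(17),13E-dien-19-oate (target; 3R,4R,5R,9S,10R)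
Conditions: TsOH·H2O (0.3 equiv), MeCN/H2O, 0 °C to rt
Reagents that add atoms: none
Why: Acid-mediated SE2' protodesilylation should deliver the proton to C9 axially from the α-face, anti to the axial C10 methyl, which moves the double bond to C8=C17 and sets 9α-H with the side chain equatorial, while the same acid cleaves the primary TBS ether.

Compound list
1 | 3-methylbut-2-en-1-ol (prenol) | CC(C)=CCO | starting material
2 | tert-butyldimethyl[(3-methylbut-2-en-1-yl)oxy]silane | CC(C)=CCO[Si](C)(C)C(C)(C)C | intermediate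
3 | (2E)-4-(tert-butyldimethylsilyloxy)-2-methylbut-2-en-1-ol | OC/C(C)=C/CO[Si](C)(C)C(C)(C)C | intermediate
4 | [(2E)-4-bromo-3-methylbut-2-en-1-yl]oxy(tert-butyl)dimethylsilane | BrC/C(C)=C/CO[Si](C)(C)C(C)(C)C | intermediate
5 | methyl 2-methyl-3-oxobutanoate | COC(=O)C(C)C(C)=O | starting material
6 | sodium lithium C2,C4-dianion of 5 | [CH2-]C(=O)[C-](C)C(=O)OC.[Na+].[Li+] | intermediate (not isolated)
7 | methyl (6E)-8-(tert-butyldimethylsilyloxy)-2,6-dimethyl-3-oxooct-6-enoate | COC(=O)C(C)C(=O)CC/C(C)=C/CO[Si](C)(C)C(C)(C)C | intermediate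
8 | methyl (2E,6E)-8-(tert-butyldimethylsilyloxy)-2,6-dimethyl-3-(tosyloxy)octa-2,6-dienoate | COC(=O)/C(C)=C(/OS(=O)(=O)c1ccc(C)cc1)CC/C(C)=C/CO[Si](C)(C)C(C)(C)C | intermediate
9 | (2-bromoprop-2-en-1-yl)trimethylsilane | C=C(Br)C[Si](C)(C)C | starting material
10 | [3-(trimethylsilyl)prop-1-en-2-yl]lithium | [Li]C(=C)C[Si](C)(C)C | intermediate (not isolated)
11 | chloro[3-(trimethylsilyl)prop-1-en-2-yl]zinc | Cl[Zn]C(=C)C[Si](C)(C)C | intermediate (not isolated)
12 | methyl (2E,6E)-8-(tert-butyldimethylsilyloxy)-2,6-dimethyl-3-[3-(trimethylsilyl)prop-1-en-2-yl]octa-2,6-dienoate | COC(=O)/C(C)=C(/C(=C)C[Si](C)(C)C)CC/C(C)=C/CO[Si](C)(C)C(C)(C)C | intermediate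
13 | (2E,6E)-8-(tert-butyldimethylsilyloxy)-2,6-dimethyl-3-[3-(trimethylsilyl)prop-1-en-2-yl]octa-2,6-dien-1-ol | OC/C(C)=C(/C(=C)C[Si](C)(C)C)CC/C(C)=C/CO[Si](C)(C)C(C)(C)C | intermediate
14 | (2E,6E)-1-bromo-8-(tert-butyldimethylsilyloxy)-2,6-dimethyl-3-[3-(trimethylsilyl)prop-1-en-2-yl]octa-2,6-diene | BrC/C(C)=C(/C(=C)C[Si](C)(C)C)CC/C(C)=C/CO[Si](C)(C)C(C)(C)C | intermediate
15 | N-tert-butylethanimine | CC=NC(C)(C)C | starting material
16 | N-lithio-N-tert-butylethenamine (aza-enolate of 15) | C=CN([Li])C(C)(C)C | intermediate (not isolated)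
17 | N-tert-butylimine of aldehyde 18 | CC(C)(C)N=CCC/C(C)=C(/C(=C)C[Si](C)(C)C)CC/C(C)=C/CO[Si](C)(C)C(C)(C)C | intermediate (not isolated)
18 | (4E,8E)-10-(tert-butyldimethylsilyloxy)-4,8-dimethyl-5-[3-(trimethylsilyl)prop-1-en-2-yl]deca-4,8-dienal | O=CCC/C(C)=C(/C(=C)C[Si](C)(C)C)CC/C(C)=C/CO[Si](C)(C)C(C)(C)C | intermediate
19 | (4S)-4-benzyl-3-propanoyl-1,3-oxazolidin-2-one | CCC(=O)N1[C@@H](Cc2ccccc2)COC1=O | starting material
20 | (Z)-dibutylboron enolate of 19 | C/C=C(\OB(CCCC)CCCC)N1[C@@H](Cc2ccccc2)COC1=O | intermediate (not isolated)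
21 | (4S)-4-benzyl-3-[(2S,3R,6E,10E)-12-(tert-butyldimethylsilyloxy)-3-hydroxy-2,6,10-trimethyl-7-[3-(trimethylsilyl)prop-1-en-2-yl]dodeca-6,10-dienoyl]-1,3-oxazolidin-2-one | O=C1OC[C@H](Cc2ccccc2)N1C(=O)[C@@H](C)[C@H](O)CC/C(C)=C(/C(=C)C[Si](C)(C)C)CC/C(C)=C/CO[Si](C)(C)C(C)(C)C | intermediate
22 | methyl (2S,3R,6E,10E)-12-(tert-butyldimethylsilyloxy)-3-hydroxy-2,6,10-trimethyl-7-[3-(trimethylsilyl)prop-1-en-2-yl]dodeca-6,10-dienoate | C=C(C[Si](C)(C)C)/C(CC/C(C)=C/CO[Si](C)(C)C(C)(C)C)=C(\C)CC[C@@H](O)[C@H](C)C(=O)OC | intermediate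
23 | (E)-1,2-bis(phenylsulfonyl)ethene | O=S(=O)(/C=C/S(=O)(=O)c1ccccc1)c1ccccc1 | starting material
24 | dilithium alkoxide enolate of 22 | C=C(C[Si](C)(C)C)/C(CC/C(C)=C/CO[Si](C)(C)C(C)(C)C)=C(\C)CC[C@@H]([O-])C(C)=C([O-])OC.[Li+].[Li+] | intermediate (not isolated)
25 | methyl (2R,3R,6E,10E)-12-(tert-butyldimethylsilyloxy)-3-hydroxy-2,6,10-trimethyl-2-[(E)-2-(phenylsulfonyl)ethenyl]-7-[3-(trimethylsilyl)prop-1-en-2-yl]dodeca-6,10-dienoate | C=C(C[Si](C)(C)C)/C(CC/C(C)=C/CO[Si](C)(C)C(C)(C)C)=C(\C)CC[C@@H](O)[C@](/C=C/S(=O)(=O)c1ccccc1)(C)C(=O)OC | intermediate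
26 | 3-O-acetate of 25 (Diels–Alder triene) | C=C(C[Si](C)(C)C)/C(CC/C(C)=C/CO[Si](C)(C)C(C)(C)C)=C(\C)CC[C@@H](OC(C)=O)[C@](/C=C/S(=O)(=O)c1ccccc1)(C)C(=O)OC | intermediate
27 | methyl 3α-acetoxy-15-(tert-butyldimethylsilyloxy)-6α-(phenylsulfonyl)-17-(trimethylsilyl)labda-8(9),13E-dien-19-oate | C[Si](C)(C)CC=1C[C@H](S(=O)(=O)c3ccccc3)[C@@H]2[C@](C)(CC[C@@H](OC(C)=O)[C@]2(C)C(=O)OC)C=1CC/C(C)=C/CO[Si](C)(C)C(C)(C)C | intermediate
28 | methyl 3α-acetoxy-15-(tert-butyldimethylsilyloxy)-17-(trimethylsilyl)labda-8(9),13E-dien-19-oate | C[Si](C)(C)CC=1CC[C@@H]2[C@](C)(CC[C@@H](OC(C)=O)[C@]2(C)C(=O)OC)C=1CC/C(C)=C/CO[Si](C)(C)C(C)(C)C | intermediate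
29 | methyl 3α-acetoxy-15-hydroxylabda-8(17),13E-dien-19-oate | C=C1CC[C@@H]2[C@](C)(CC[C@@H](OC(C)=O)[C@]2(C)C(=O)OC)[C@H]1CC/C(C)=C/CO | target

Total step count: 16. Longest linear sequence: 16 steps (from 1 to 29; the route is linear, with 5, 9, 15, 19 and 23 entering as commercial reagents).

Steps most likely to fail

Step 14 (key step). The two chair-like exo transition states may be too close in energy, so that the diastereomer with the opposite configuration at C5 and C10 forms alongside; endo-tether closure to the cis-decalin or a [1,5]-hydrogen shift of the diene may also compete at the temperature needed. The fallback sets out from 25 and makes C3 a temporary sp2 centre. Oxidation with Dess–Martin periodinane should give the 3-oxo triene F1, in which the chair with the axial ester is favoured by dipole minimisation next to the ketone as well as by the methyl–methyl contact. Heating under the conditions of step 14 should give the 3-oxo cycloadduct F2. L-Selectride attacks the ring ketone from the equatorial direction and should give the axial 3α-alcohol F3. Acetylation (Ac2O, DMAP) returns to the route at 27.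

Step 12. The alkoxide oxygen may add to the bis-sulfone in place of the hindered tetrasubstituted enolate carbon, or the addition–elimination may stall or give E/Z mixtures. The fallback sets out from 22 and uses a small electrophile first. The same dianion 24 is trapped with monomeric formaldehyde, again anti to the C2 chain, to give the C4-hydroxymethyl diol F4. Oxidation of the primary alcohol with TEMPO and PhI(OAc)2 should give the C4-formyl β-hydroxy ester F5. A Horner–Wadsworth–Emmons reaction with diethyl (phenylsulfonylmethyl)phosphonate (LiCl, DBU, MeCN) builds the (E)-vinyl sulfone and returns to the route at 25.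

Step 6. Oxidative addition into the hindered, fully substituted enol tosylate may be slow, and prolonged heating with palladium may erode the olefin geometry. The fallback sets out from 7 and replaces the palladium cross-coupling by a copper addition–elimination. Diethyl chlorophosphate with Et3N and DMAP in DMPU should give the (E)-enol diethyl phosphate F6. The alkenyllithium 10 and CuI (2:1) give the Gilman cuprate F7, which should displace the phosphate with retention by conjugate addition–elimination at −78 °C and return to the route at 12.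

Further compounds
F1 | step 14 | methyl (6E,10E)-12-(tert-butyldimethylsilyloxy)-2,6,10-trimethyl-3-oxo-2-[(E)-2-(phenylsulfonyl)ethenyl]-7-[3-(trimethylsilyl)prop-1-en-2-yl]dodeca-6,10-dienoate (3-oxo triene, C4 as in 25) | C=C(C[Si](C)(C)C)/C(CC/C(C)=C/CO[Si](C)(C)C(C)(C)C)=C(\C)CCC(=O)[C@](/C=C/S(=O)(=O)c1ccccc1)(C)C(=O)OC
F2 | step 14 | methyl 3-oxo-15-(tert-butyldimethylsilyloxy)-6α-(phenylsulfonyl)-17-(trimethylsilyl)labda-8(9),13E-dien-19-oate | C[Si](C)(C)CC=1C[C@H](S(=O)(=O)c3ccccc3)[C@@H]2[C@](C)(CCC(=O)[C@]2(C)C(=O)OC)C=1CC/C(C)=C/CO[Si](C)(C)C(C)(C)C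
F3 | step 14 | methyl 3α-hydroxy-15-(tert-butyldimethylsilyloxy)-6α-(phenylsulfonyl)-17-(trimethylsilyl)labda-8(9),13E-dien-19-oate | C[Si](C)(C)CC=1C[C@H](S(=O)(=O)c3ccccc3)[C@@H]2[C@](C)(CC[C@@H](O)[C@]2(C)C(=O)OC)C=1CC/C(C)=C/CO[Si](C)(C)C(C)(C)C
F4 | step 12 | methyl (6E,10E)-12-(tert-butyldimethylsilyloxy)-3-hydroxy-2-(hydroxymethyl)-2,6,10-trimethyl-7-[3-(trimethylsilyl)prop-1-en-2-yl]dodeca-6,10-dienoate (C4-hydroxymethyl diol) | C=C(C[Si](C)(C)C)/C(CC/C(C)=C/CO[Si](C)(C)C(C)(C)C)=C(\C)CC[C@@H](O)[C@](CO)(C)C(=O)OC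
F5 | step 12 | methyl (6E,10E)-12-(tert-butyldimethylsilyloxy)-2-formyl-3-hydroxy-2,6,10-trimethyl-7-[3-(trimethylsilyl)prop-1-en-2-yl]dodeca-6,10-dienoate (C4-formyl β-hydroxy ester) | C=C(C[Si](C)(C)C)/C(CC/C(C)=C/CO[Si](C)(C)C(C)(C)C)=C(\C)CC[C@@H](O)[C@](C=O)(C)C(=O)OC
F6 | step 6 | methyl (2E,6E)-8-(tert-butyldimethylsilyloxy)-3-[(diethoxyphosphoryl)oxy]-2,6-dimethylocta-2,6-dienoate | COC(=O)/C(C)=C(/OP(=O)(OCC)OCC)CC/C(C)=C/CO[Si](C)(C)C(C)(C)C
F7 | step 6 | lithium bis[3-(trimethylsilyl)prop-1-en-2-yl]cuprate | [Li+].C=C(C[Si](C)(C)C)[Cu-]C(=C)C[Si](C)(C)C
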